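Assumption: chain atoms are numbered C1 (CO2H) to C16 (CH2Ph) as in the parent 16-phenylhexadecanoic acid; commercial 1 and 5 are taken as ≥98% ee.

## Retrosynthetic overview

1. The single ring (the 1,2-dioxane) is closed last, as in the presumed biosynthesis: a C6 hydroperoxide, made from O2 and the 1,1-disubstituted alkene of 10, adds to the C3 ketone; the same flask frees the acid (10 → 14).
2. 10 ⇐ 9 by Claisen condensation with tert-butyl acetate (C2–C3 bond); 9 ⇐ 8 by methylenation at C6.
3. 8 ⇐ acid chloride of 4 (C6–C16) + zinc homoenolate from 5 (C3–C5), forming C5–C6; the C4 stereocentre is bought with 5.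
4. 4 ⇐ (R)-citronellic acid 1 + 6-phenylhex-1-ene 2 by cross-metathesis and hydrogenation; the C8 stereocentre is bought with 1.
5. Stereocentres: C8 and C4 from the chiral pool; C3 by anomeric equilibration; C6 is created in the last step by radical O2 capture without facial control (about 1:1), and the 6S epimer is obtained by separating the two diastereomers.

## Route

Step 1
Reactants: 1 (3R)-3,7-dimethyloct-6-enoic acid [(R)-citronellic acid]; 2 6-phenylhex-1-ene
Product: 4 (3R)-3-methyl-11-phenylundecanoic acid, via alkenoic acid 3 (not isolated)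
Conditions: 2 (3 equiv), second-generation Grubbs catalyst (2 mol%), CH2Cl2, 40 °C; evaporate; then H2 (1 atm), 10% Pd/C, EtOAc, rt; acid–base extraction
Reagents that add atoms: none
Why: Olefin cross-metathesis swaps the isopropylidene end of 1 for the alkylidene of 2 (2-methylpropene is lost) and catalytic hydrogenation then saturates the new alkene, so the stereocentre of 1 (C8 of the target, R) is never touched and the acid is freed from neutral hydrocarbon by-products by base extraction.

Step 2
Reactants: 4 (3R)-3-methyl-11-phenylundecanoic acid; 5 methyl (2S)-3-bromo-2-methylpropanoate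
Product: 8 methyl (2R,6R)-2,6-dimethyl-4-oxo-14-phenyltetradecanoate, via acid chloride 6 (not isolated), via organozinc bromide 7 (not isolated)
Conditions: 4: (COCl)2, cat. DMF, CH2Cl2, 0 °C to rt, evaporate; 5: Zn dust, LiCl, THF, 45 °C; combine, Pd(PPh3)4 (3 mol%), THF, 0 °C to rt
Reagents that add atoms: none
Why: Negishi-type acylation, in which Pd(PPh3)4 couples the ester-stabilised primary alkylzinc 7 with acid chloride 6 to the γ-keto ester without enolising either partner, so the stereocentre of 5 (C4 of the target, R) and that of 4 are carried over unchanged.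

Step 3
Reactants: 8 methyl (2R,6R)-2,6-dimethyl-4-oxo-14-phenyltetradecanoate
Product: 9 methyl (2R,6R)-2,6-dimethyl-4-methylidene-14-phenyltetradecanoate
Conditions: Ph3PCH3Br (1.5 equiv), KOtBu (1.4 equiv), THF, 0 °C; then 8, 0 °C to rt
Reagents that add atoms: methyltriphenylphosphonium bromide, C[P+](c1ccccc1)(c1ccccc1)c1ccccc1.[Br-]
Why: Wittig methylenation of the unhindered dialkyl ketone is faster than any reaction at the ester, and because the ylide is kept free of excess alkoxide the ester α-stereocentre is not epimerised.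

Step 4
Reactants: 9 methyl (2R,6R)-2,6-dimethyl-4-methylidene-14-phenyltetradecanoate
Product: 10 tert-butyl (4R,8R)-4,8-dimethyl-6-methylidene-3-oxo-16-phenylhexadecanoate
Conditions: tert-butyl acetate (3.5 equiv), LDA (3.5 equiv), THF, −78 °C; then 9, −78 to −40 °C; AcOH quench at −78 °C
Reagents that add atoms: tert-butyl acetate, CC(=O)OC(C)(C)C
Why: Crossed Claisen condensation, in which the lithium enolate of tert-butyl acetate adds to the methyl ester at low temperature faster than it deprotonates the α-branched ester, and the product is stored as its C2 enolate, which shields C4 from epimerisation.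

Step 5
Reactants: 10 tert-butyl (4R,8R)-4,8-dimethyl-6-methylidene-3-oxo-16-phenylhexadecanoate
Product: 14 2-[(3S,4R,6S)-3-hydroxy-4,6-dimethyl-6-[(2R)-2-methyl-10-phenyldecyl]-1,2-dioxan-3-yl]acetic acid, via silyl peroxide 11 (not isolated), via hydroperoxy ketone 12 (not isolated), via hemiketal tert-butyl ester 13 (not isolated)
Conditions: Co(thd)2 (10 mol%; thd = 2,2,6,6-tetramethylheptane-3,5-dionate), Et3SiH (2.5 equiv), O2 (1 atm), ClCH2CH2Cl, rt; short silica plug, evaporate; then TFA/CH2Cl2/H2O (20:78:2), 0 °C to rt; reversed-phase HPLC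
Reagents that add atoms: dioxygen, O=O
Why: Isayama–Mukaiyama hydroperoxysilylation (cobalt hydride hydrogen-atom transfer gives the tertiary C6 radical, which captures O2) followed by acid-mediated desilylation, intramolecular peroxy-hemiketalisation onto the C3 ketone and tert-butyl ester acidolysis; C6 forms without facial bias (about 1:1, the 6S epimer is separated from the 6R epimer by HPLC), C3 settles by ring–chain equilibration with OH axial (anomeric effect) and CH2CO2H equatorial (3S), and C4 and C8 are untouched.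

## Compound list

1 | (3R)-3,7-dimethyloct-6-enoic acid [(R)-citronellic acid] | C[C@H](CCC=C(C)C)CC(=O)O | starting material
2 | 6-phenylhex-1-ene | C=CCCCCc1ccccc1 | starting material
3 | (3R,6E)-3-methyl-11-phenylundec-6-enoic acid (E major, some Z) | C[C@H](CC/C=C/CCCCc1ccccc1)CC(=O)O | intermediate
4 | (3R)-3-methyl-11-phenylundecanoic acid | C[C@H](CCCCCCCCc1ccccc1)CC(=O)O | intermediate
5 | methyl (2S)-3-bromo-2-methylpropanoate | BrC[C@@H](C)C(=O)OC | starting material
6 | (3R)-3-methyl-11-phenylundecanoyl chloride | C[C@H](CCCCCCCCc1ccccc1)CC(=O)Cl | intermediate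
7 | [(2S)-3-methoxy-2-methyl-3-oxopropyl]zinc bromide | Br[Zn]C[C@@H](C)C(=O)OC | intermediate
8 | methyl (2R,6R)-2,6-dimethyl-4-oxo-14-phenyltetradecanoate | C[C@H](CCCCCCCCc1ccccc1)CC(=O)C[C@@H](C)C(=O)OC | intermediate
9 | methyl (2R,6R)-2,6-dimethyl-4-methylidene-14-phenyltetradecanoate | C[C@H](CCCCCCCCc1ccccc1)CC(=C)C[C@@H](C)C(=O)OC | intermediate
10 | tert-butyl (4R,8R)-4,8-dimethyl-6-methylidene-3-oxo-16-phenylhexadecanoate | C[C@H](CCCCCCCCc1ccccc1)CC(=C)C[C@@H](C)C(=O)CC(=O)OC(C)(C)C | intermediate
11 | tert-butyl (4R,6S,8R)-4,6,8-trimethyl-3-oxo-16-phenyl-6-[(triethylsilyl)peroxy]hexadecanoate | C[C@H](CCCCCCCCc1ccccc1)C[C@](C)(OO[Si](CC)(CC)CC)C[C@@H](C)C(=O)CC(=O)OC(C)(C)C | intermediate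
12 | tert-butyl (4R,6S,8R)-6-hydroperoxy-4,6,8-trimethyl-3-oxo-16-phenylhexadecanoate | C[C@H](CCCCCCCCc1ccccc1)C[C@](C)(OO)C[C@@H](C)C(=O)CC(=O)OC(C)(C)C | intermediate
13 | tert-butyl 2-[(3S,4R,6S)-3-hydroxy-4,6-dimethyl-6-[(2R)-2-methyl-10-phenyldecyl]-1,2-dioxan-3-yl]acetate | C[C@H](CCCCCCCCc1ccccc1)C[C@@]1(C)C[C@@H](C)[C@](O)(CC(=O)OC(C)(C)C)OO1 | intermediate
14 | 2-[(3S,4R,6S)-3-hydroxy-4,6-dimethyl-6-[(2R)-2-methyl-10-phenyldecyl]-1,2-dioxan-3-yl]acetic acid | C[C@H](CCCCCCCCc1ccccc1)C[C@@]1(C)C[C@@H](C)[C@](O)(CC(=O)O)OO1 | target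

## Step count and risks

Total steps: 5. Longest linear sequence: 5 (1 → 4 → 8 → 9 → 10 → 14).

**Step 5 (most likely to fail).** Two things can go wrong: the β-keto ester of 10 may bind cobalt or be oxygenated at C2, and the C6 epimers form in about equal amounts whatever is done. The fallback installs the peroxide before the 1,3-dicarbonyl exists; it sets out from 9 and comes back to the route at 11. Saponification of 9 (LiOH, THF/H2O) gives (2R,6R)-2,6-dimethyl-4-methylidene-14-phenyltetradecanoic acid F1. The same cobalt/Et3SiH/O2 hydroperoxysilylation on this simple acid (aqueous work-up to hydrolyse any silyl ester) gives (2R,4S,6R)-2,4,6-trimethyl-14-phenyl-4-[(triethylsilyl)peroxy]tetradecanoic acid F2, together with its 4-epimer. Activation with carbonyldiimidazole gives the acyl imidazolide F3. Reaction with Mg(O2CCH2CO2tBu)2 (Masamune–Brooks decarboxylative Claisen, near-neutral) then passes through the acylmalonate half-ester F4 and, after loss of CO2, gives silyl peroxide 11, which enters the acid stage of step 5. This does not cure the C6 ratio; separation remains necessary.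

**Step 4.** The α-branched methyl ester may react sluggishly or epimerise at C4 under the basic Claisen conditions. The fallback sets out from 9 and comes back at 10. DIBAL-H reduction at −78 °C gives (2R,6R)-2,6-dimethyl-4-methylidene-14-phenyltetradecanal F5. Roskamp homologation with tert-butyl diazoacetate and catalytic SnCl2 in CH2Cl2 at rt, a Lewis-acid route with no enolate, inserts the CH(CO2tBu) unit into the aldehyde C–H bond to give 10 directly.

**Step 1.** Cross-metathesis at the trisubstituted prenyl-type alkene may stall or be swamped by homodimer of 2. The fallback replaces metathesis by olefination; it sets out from 1 and comes back at 4. Ozonolysis of 1 (O3, CH2Cl2/MeOH, −78 °C; Me2S) gives (3R)-3-methyl-6-oxohexanoic acid F6. Triphenyl(5-phenylpentyl)phosphonium bromide F7 is prepared from (5-bromopentyl)benzene and PPh3. Wittig reaction of F6 with the ylide of F7 (NaHMDS, 2.2 equiv, THF, −78 °C to rt) gives (3R,6Z)-3-methyl-11-phenylundec-6-enoic acid F8. Hydrogenation (H2, 10% Pd/C, EtOAc) returns 4.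

Further compounds
F1 | step 5 | (2R,6R)-2,6-dimethyl-4-methylidene-14-phenyltetradecanoic acid | C[C@H](CCCCCCCCc1ccccc1)CC(=C)C[C@@H](C)C(=O)O
F2 | step 5 | (2R,4S,6R)-2,4,6-trimethyl-14-phenyl-4-[(triethylsilyl)peroxy]tetradecanoic acid | C[C@H](CCCCCCCCc1ccccc1)C[C@](C)(OO[Si](CC)(CC)CC)C[C@@H](C)C(=O)O
F3 | step 5 | 1-[(2R,4S,6R)-2,4,6-trimethyl-14-phenyl-4-[(triethylsilyl)peroxy]tetradecanoyl]imidazole | C[C@H](CCCCCCCCc1ccccc1)C[C@](C)(OO[Si](CC)(CC)CC)C[C@@H](C)C(=O)n1ccnc1
F4 | step 5 | (2RS)-3-tert-butoxy-3-oxo-2-[(2R,4S,6R)-2,4,6-trimethyl-14-phenyl-4-[(triethylsilyl)peroxy]tetradecanoyl]propanoic acid (magnesium salt in the flask) | C[C@H](CCCCCCCCc1ccccc1)C[C@](C)(OO[Si](CC)(CC)CC)C[C@@H](C)C(=O)C(C(=O)O)C(=O)OC(C)(C)C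
F5 | step 4 | (2R,6R)-2,6-dimethyl-4-methylidene-14-phenyltetradecanal | C[C@H](CCCCCCCCc1ccccc1)CC(=C)C[C@@H](C)C=O
F6 | step 1 | (3R)-3-methyl-6-oxohexanoic acid | C[C@H](CCC=O)CC(=O)O
F7 | step 1 | triphenyl(5-phenylpentyl)phosphonium bromide | [Br-].c1ccc(cc1)CCCCC[P+](c1ccccc1)(c1ccccc1)c1ccccc1
F8 | step 1 | (3R,6Z)-3-methyl-11-phenylundec-6-enoic acid | C[C@H](CC/C=C\CCCCc1ccccc1)CC(=O)O
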